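Labels: C1 quaternary carbon, C2 CH-prenyl, C3 CH2, C4 and C7 bridgeheads, C5/O6 lactone, C8 ring ketone, C9 CH-isobutyryl, C10 bridge ketone. The five-membered ring C4–C5–O6–C7–C10 is a C,C-dialkylated tetronic acid, so C4 is a latent soft nucleophile, while C3–C2 fits a 2-substituted allyl unit. Cutting C3–C4 opens the eight-membered carbocycle (C1–C4, C10, C7–C9). In one operation a palladium-catalysed allylation closes this ring, creates quaternary C4 and leaves a C2 methylene as the handle for the last prenyl group. The precursor is an enantiopure 5-acyl-3,5-diprenyltetronic acid whose acyl chain carries C1 and ends in an allylic methyl carbonate.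

Key step: step 14

Assumption: a hand geometric model of the bicyclo[5.2.1] core puts the C2 prenyl, C1 homoprenyl and C9 isobutyryl groups of the target on the outer rim and C2–H, C9–H and the C1 methyl inside. The target configurations at C2 (set at aldehyde 31) and C9 (set at β-diketone 40) are therefore taken as the thermodynamic ones.

Step 1
Reactants: 1 geraniol
Product: 2 geranyl diethyl phosphate
Conditions: ClP(O)(OEt)2, Et3N, DMAP (cat.), CH2Cl2, 0 °C → rt
Reagents that add atoms: diethyl chlorophosphate, CCOP(=O)(Cl)OCC
Why: O-Phosphorylation of a primary allylic alcohol is routine and leaves untouched the E-trisubstituted alkene, whose geometry defines the prochiral face used in step 2.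

Step 2
Reactants: 3 TBS propargyl ether; 2 geranyl diethyl phosphate
Product: 5 (S)-1,4-diene TBS ether, via alkenylaluminium 4 (not isolated)
Conditions: 3, DIBAL-H, NiCl2(dppp) (3 mol %), THF, 0 °C → rt; then 2, chiral sulfonate-NHC–Ag complex (2.5 mol %, antipode giving S), CuCl2·2H2O (5 mol %), THF, −15 °C
Reagents that add atoms: none
Why: Nickel-catalysed hydroalumination puts aluminium on the internal alkyne carbon, and copper–NHC-catalysed enantioselective allylic substitution (SN2′ mode) then delivers this alkenyl group to the disubstituted alkene terminus of 2, a reaction type established for all-carbon quaternary centres from geranyl-type phosphates and for alkenylaluminiums substituted at the metal-bearing carbon, so the chiral ligand sets C1.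

Step 3
Reactants: 5 (S)-1,4-diene TBS ether
Product: 7 primary alcohol (oxygen on C8), via alkyl dicyclohexylborane 6 (not isolated)
Conditions: Cy2BH (from cyclohexene, BH3·SMe2), THF, 0 °C; then H2O2, NaOH, 0 °C
Reagents that add atoms: hydrogen peroxide, OO
Why: Hydroboration–oxidation with a bulky dialkylborane reacts far faster with the monosubstituted vinyl group than with the hindered 1,1-disubstituted and trisubstituted alkenes, and it places oxygen on the terminal carbon (future C8) without touching C1.

Step 4
Reactants: 7 primary alcohol
Product: 8 C8 aldehyde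
Conditions: DMP, CH2Cl2, 0 °C → rt
Reagents that add atoms: none
Why: Dess–Martin oxidation stops at the aldehyde under near-neutral conditions that leave the silyl ether and the alkenes alone.

Step 5
Reactants: 9 methyl (R)-glycidate; 10 2-methylprop-1-enylmagnesium bromide
Product: 11 methyl (R)-2-hydroxy-5-methylhex-4-enoate
Conditions: CuI (15 mol %), THF, −60 → −30 °C
Reagents that add atoms: none
Why: Copper-catalysed Grignard opening of the epoxide occurs at the unsubstituted carbon faster than addition to the ester at low temperature, so the oxygen-bearing stereocentre (future C7) is carried over unchanged as R.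

Step 6
Reactants: 11 hydroxy ester
Product: 12 (R)-2-hydroxy-5-methylhex-4-enoic acid
Conditions: LiOH, THF/H2O, 0 °C; 1 M HCl to pH 3
Reagents that add atoms: lithium hydroxide, [Li+].[OH-]
Why: Mild saponification of an α-hydroxy ester keeps the configuration because the carboxylate formed resists enolisation.

Step 7
Reactants: 12 hydroxy acid
Product: 14 cis-(2R,5R)-dioxolanone, via bis-TMS derivative 13 (not isolated)
Conditions: TMSCl, Et3N, CH2Cl2, rt, filter; then t-BuCHO, TMSOTf (5 mol %), CH2Cl2, −78 °C
Reagents that add atoms: pivalaldehyde, CC(C)(C)C=O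
Why: Silyl-transfer acetalisation of the bis-silyl derivative is a kinetic, aprotic route to 2-tert-butyl-1,3-dioxolan-4-ones that favours the cis isomer (new acetal centre R, relayed from the resident centre) and at −78 °C keeps the prenyl alkene out of Prins and lactonisation pathways, and the minor trans isomer is removed by chromatography because the acetal centre alone controls step 8.

Step 8
Reactants: 14 cis-dioxolanone; 8 C8 aldehyde
Product: 16 aldol adduct (C8 carbinol epimers), via dioxolanone lithium enolate 15 (not isolated)
Conditions: LDA, THF, −78 °C; then 8, −78 °C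
Reagents that add atoms: none
Why: This is self-regeneration of stereocentres, in which the planar lithium enolate keeps only the acetal centre, whose tert-butyl group blocks one face, so the aldol addition occurs anti to it and builds quaternary C7 in the required sense, while the C8 carbinol mixture disappears in step 9.

Step 9
Reactants: 16 aldol adduct
Product: 17 β-keto dioxolanone
Conditions: DMP, CH2Cl2, rt
Reagents that add atoms: none
Why: Dess–Martin oxidation converts both carbinol epimers into one ketone, which cannot enolise at C7 and is therefore configurationally safe.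

Step 10
Reactants: 17 β-keto dioxolanone
Product: 18 (Z)-TBS enol ether
Conditions: TBSOTf, Et3N, CH2Cl2, 0 °C → rt
Reagents that add atoms: tert-butyldimethylsilyl triflate, CC(C)(C)[Si](C)(C)OS(=O)(=O)C(F)(F)F
Why: Soft enolisation with a silyl triflate and an amine can only run toward C9, and the enol silane masks the C8 ketone against nucleophilic attack and retro-Claisen cleavage in step 12.

Step 11
Reactants: 19 5-methylhex-4-enoic acid
Product: 20 methyl 5-methylhex-4-enoate
Conditions: MeI, K2CO3, DMF, rt
Reagents that add atoms: iodomethane, CI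
Why: SN2 O-methylation of the carboxylate gives the ester that supplies C4, C5 and the C4 prenyl group as an enolate.

Step 12
Reactants: 18 TBS enol ether; 20 methyl 5-methylhex-4-enoate
Product: 23 keto tetronic acid allylic alcohol, via ester lithium enolate 21 (not isolated), via bis-silyl tetronic acid 22 (not isolated)
Conditions: 20, LDA, THF, −78 °C; add 18, −78 → −10 °C; AcOH; then TBAF, THF, 0 °C → rt; 1 M HCl wash
Reagents that add atoms: none
Why: Crossed Claisen acylation of the ester enolate by the activated acylal carbonyl C10 (the dioxolanone route to tetronic acids) releases pivalaldehyde and the C7 alkoxide, which lactonises onto the methyl ester without touching C7, and fluoride then uncovers the C8 ketone and the allylic alcohol and drives any uncyclised or silyl-migrated material to the same product.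

Step 13
Reactants: 23 keto tetronic acid allylic alcohol
Product: 25 cyclisation precursor, via bis-carbonate 24 (not isolated)
Conditions: ClCO2Me, pyridine, CH2Cl2, 0 °C; then morpholine, 0 °C; 1 M HCl wash
Reagents that add atoms: methyl chloroformate, COC(=O)Cl
Why: Exhaustive acylation converts both the primary allylic alcohol and the acidic enol, and aminolysis then cleaves only the enol carbonate, a vinylogous mixed anhydride, so the alcohol need not be addressed selectively beside a tetronic acid.

Step 14
Reactants: 25 cyclisation precursor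
Product: 27 bridged core, via allylpalladium tetronate 26 (not isolated)
Conditions: Pd2(dba)3·CHCl3 (5 mol %), DPEphos (12 mol %), degassed THF, 2 mM, syringe-pump addition, 50 °C, no added base
Reagents that add atoms: none
Why: Pd(0) ionises the allylic carbonate with loss of CO2, and the methoxide set free is consumed at once by the tetronic acid (pKa about 4), giving zwitterion 26 in which C4 is the only soft carbon nucleophile, since C9 is an ordinary ketone methylene. This is a Tsuji–Trost allylic alkylation, known for C-allylation of 3-substituted tetronic acids, for medium-ring closures and for bridging annulations of cyclic β-dicarbonyls with 2-methylenepropane-1,3-diyl units. The eight-membered carbocycle closes by outer-sphere attack of C4 on an allyl CH2 terminus (8-exo type, palladium leaving outside the ring); as the tether sits on the central allyl carbon, both termini give the same product with C2=CH2 exocyclic. C4 is controlled by the resident C7 centre, because the chain anchored through C8 reaches only the furanone face syn to C8, which gives (R)-C4 with both bridgehead prenyl groups on the opposite face. The step needs C- over O-allylation and cyclisation over oligomerisation: the O-allyl enol ether is itself an allylic vinylogous ester that Pd(0) can re-ionise, while high dilution, the gem-dialkyl effect of C1 and three sp2 ring atoms (C2, C8, C10) favour the intramolecular path. C1 carries no hydrogen, so diene formation by β-hydride loss is excluded, and the only protic by-product is one equivalent of methanol at millimolar concentration with no base left to cleave the product.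

Step 15
Reactants: 27 bridged core
Product: 29 primary alcohol (C2 epimers), via catechol boronate 28 (not isolated)
Conditions: catecholborane, RhCl(PPh3)3 (5 mol %), THF, rt; then H2O2, pH 7 phosphate buffer, 0 °C
Reagents that add atoms: hydrogen peroxide, OO
Why: Rhodium-catalysed hydroboration with catecholborane prefers 1,1-disubstituted alkenes over ketones, ignores trisubstituted alkenes and puts boron on the exocyclic carbon, but the reagent can reach only the outer face of the folded core (the inner face looks at C10=O), which would push the new CH2 group inside, so the C2 configuration formed here is not relied on.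

Step 16
Reactants: 29 primary alcohol (C2 epimers)
Product: 31 (2S)-aldehyde, via aldehyde epimer mixture 30 (not isolated)
Conditions: DMP, CH2Cl2, rt; then DBU (20 mol %), CH2Cl2, rt
Reagents that add atoms: none
Why: Dess–Martin oxidation makes C2 the α-carbon of an aldehyde (and would restore any ring carbonyl reduced in step 15), and amidine-catalysed enolisation then equilibrates C2 to the more stable epimer with the formyl group on the outer rim, which is the S configuration of the target (thermodynamic control).

Step 17
Reactants: 31 (2S)-aldehyde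
Product: 32 (2S)-primary alcohol
Conditions: NaBH(OAc)3, THF, rt → 40 °C
Reagents that add atoms: none
Why: Triacetoxyborohydride reduces aldehydes but not ketones, all the more as C8 and C10 are flanked by fully substituted carbons, and the weakly acidic medium does not disturb C2.

Step 18
Reactants: 32 (2S)-primary alcohol
Product: 33 primary iodide
Conditions: I2, PPh3, imidazole, CH2Cl2, 0 °C → rt
Reagents that add atoms: iodine, II
Why: Appel-type iodination proceeds by SN2 at the exocyclic carbon under neutral conditions and leaves C2 untouched.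

Step 19
Reactants: 33 primary iodide; 34 1-bromo-2-methylprop-1-ene
Product: 36 C2-prenyl core, via alkylzinc iodide 35 (not isolated)
Conditions: Zn dust, LiCl, THF, 40 °C; then 34, Pd(OAc)2 (5 mol %), SPhos (10 mol %), THF, rt
Reagents that add atoms: none
Why: Lithium chloride-promoted zinc insertion gives an alkylzinc iodide that tolerates ketones and lactones, and its Negishi coupling with the alkenyl bromide completes the prenyl group without any base that could cleave the non-enolisable β-dicarbonyl array.

Step 20
Reactants: 36 C2-prenyl core; 37 isobutyraldehyde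
Product: 39 aldol adduct, via C9 lithium enolate 38 (not isolated)
Conditions: LiHMDS, THF, −78 °C; then 37, −78 °C; cold aqueous quench
Reagents that add atoms: none
Why: C9 carries the only α-hydrogens of the molecule, so the hindered amide base forms a single lithium enolate, whose aldol addition to the small aldehyde should take place from the outer face, and both new centres are provisional.

Step 21
Reactants: 39 aldol adduct
Product: 40 target CNP0121153.1
Conditions: DMP, CH2Cl2, rt; then Et3N (cat.), CH2Cl2, rt
Reagents that add atoms: none
Why: Dess–Martin oxidation of the β-hydroxy ketone gives the 1,3-diketone, in which the acidic C9–H equilibrates to the more stable R epimer with the isobutyryl group on the outer rim, syn to the C1 methyl (thermodynamic control).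

Compound list
1 | geraniol | CC(C)=CCC/C(C)=C/CO | starting material
2 | geranyl diethyl phosphate | CC(C)=CCC/C(C)=C/COP(=O)(OCC)OCC | intermediate
3 | tert-butyldimethyl(prop-2-yn-1-yloxy)silane | C#CCO[Si](C)(C)C(C)(C)C | starting material
4 | [3-(TBSO)prop-1-en-2-yl]diisobutylaluminium (not isolated) | C=C(CO[Si](C)(C)C(C)(C)C)[Al](CC(C)C)CC(C)C | intermediate
5 | (3S)-3,7-dimethyl-2-methylidene-3-vinyloct-6-en-1-yl TBS ether (C1 = S) | CC(C)=CCC[C@@](C)(C=C)C(=C)CO[Si](C)(C)C(C)(C)C | intermediate
6 | B-alkyl dicyclohexylborane from 5, boron on C8 (not isolated) | CC(C)=CCC[C@@](C)(CCB(C1CCCCC1)C1CCCCC1)C(=C)CO[Si](C)(C)C(C)(C)C | intermediate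
7 | (3S)-3,7-dimethyl-3-[3-(TBSO)prop-1-en-2-yl]oct-6-en-1-ol | CC(C)=CCC[C@@](C)(CCO)C(=C)CO[Si](C)(C)C(C)(C)C | intermediate
8 | (3S)-3,7-dimethyl-3-[3-(TBSO)prop-1-en-2-yl]oct-6-enal | CC(C)=CCC[C@@](C)(CC=O)C(=C)CO[Si](C)(C)C(C)(C)C | intermediate
9 | methyl (2R)-oxirane-2-carboxylate | COC(=O)[C@H]1CO1 | starting material
10 | 2-methylprop-1-enylmagnesium bromide | CC(C)=C[Mg]Br | starting material
11 | methyl (2R)-2-hydroxy-5-methylhex-4-enoate | COC(=O)[C@H](O)CC=C(C)C | intermediate
12 | (2R)-2-hydroxy-5-methylhex-4-enoic acid | OC(=O)[C@H](O)CC=C(C)C | intermediate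
13 | trimethylsilyl (2R)-5-methyl-2-(trimethylsilyloxy)hex-4-enoate (not isolated) | C[Si](C)(C)OC(=O)[C@H](O[Si](C)(C)C)CC=C(C)C | intermediate
14 | (2R,5R)-2-tert-butyl-5-(3-methylbut-2-enyl)-1,3-dioxolan-4-one (cis) | CC(C)(C)[C@H]1OC(=O)[C@@H](CC=C(C)C)O1 | intermediate
15 | lithium enolate of 14 (not isolated) | CC(C)(C)[C@H]1OC(O[Li])=C(CC=C(C)C)O1 | intermediate
16 | (2R,5S)-dioxolanone aldol adduct, C7 quaternary, C1 S, C8 carbinol epimers | CC(C)(C)[C@H]1OC(=O)[C@](CC=C(C)C)(C(O)C[C@](C)(CCC=C(C)C)C(=C)CO[Si](C)(C)C(C)(C)C)O1 | intermediate
17 | (2R,5S)-β-keto dioxolanone (C8 ketone) | CC(C)(C)[C@H]1OC(=O)[C@](CC=C(C)C)(C(=O)C[C@](C)(CCC=C(C)C)C(=C)CO[Si](C)(C)C(C)(C)C)O1 | intermediate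
18 | (Z)-TBS enol ether of 17 (C8=C9) | CC(C)(C)[C@H]1OC(=O)[C@](CC=C(C)C)(/C(O[Si](C)(C)C(C)(C)C)=C/[C@](C)(CCC=C(C)C)C(=C)CO[Si](C)(C)C(C)(C)C)O1 | intermediate
19 | 5-methylhex-4-enoic acid | CC(C)=CCCC(=O)O | starting material
20 | methyl 5-methylhex-4-enoate | CC(C)=CCCC(=O)OC | intermediate
21 | lithium enolate of 20 (not isolated) | CC(C)=CCC=C(OC)O[Li] | intermediate
22 | 3,5-diprenyltetronic acid with C8 TBS enol ether and allylic TBS ether (not isolated) | CC(C)=CCC[C@@](C)(/C=C(O[Si](C)(C)C(C)(C)C)/[C@]1(CC=C(C)C)OC(=O)C(CC=C(C)C)=C1O)C(=C)CO[Si](C)(C)C(C)(C)C | intermediate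
23 | 5-acyl-3,5-diprenyltetronic acid with free allylic alcohol (C1 S, C7 R; may rest as its C8 lactol) | CC(C)=CCC[C@@](C)(CC(=O)[C@]1(CC=C(C)C)OC(=O)C(CC=C(C)C)=C1O)C(=C)CO | intermediate
24 | enol and allylic bis(methyl carbonate) of 23 (not isolated) | CC(C)=CCC[C@@](C)(CC(=O)[C@]1(CC=C(C)C)OC(=O)C(CC=C(C)C)=C1OC(=O)OC)C(=C)COC(=O)OC | intermediate
25 | cyclisation precursor: 5-acyl-3,5-diprenyltetronic acid with allylic methyl carbonate (C1 S, C7 R) | CC(C)=CCC[C@@](C)(CC(=O)[C@]1(CC=C(C)C)OC(=O)C(CC=C(C)C)=C1O)C(=C)COC(=O)OC | intermediate
26 | η3-allylpalladium tetronate zwitterion, drawn as σ-allyl, ligands omitted (not isolated) | CC(C)=CCC[C@@](C)(CC(=O)[C@]1(CC=C(C)C)OC(=O)C(CC=C(C)C)=C1[O-])C(=C)C[Pd+] | intermediate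
27 | bridged core with C2 methylene and C9 methylene (C1 S, C4 R, C7 S) | CC(C)=CCC[C@]1(C)C(=C)C[C@@]2(CC=C(C)C)C(=O)O[C@@](CC=C(C)C)(C(=O)C1)C2=O | intermediate
28 | catechol boronate, boron on the exocyclic carbon, C2 epimers (not isolated) | CC(C)=CCC[C@]1(C)C(CB3Oc4ccccc4O3)C[C@@]2(CC=C(C)C)C(=O)O[C@@](CC=C(C)C)(C(=O)C1)C2=O | intermediate
29 | C2-hydroxymethyl core, C2 epimers | CC(C)=CCC[C@]1(C)C(CO)C[C@@]2(CC=C(C)C)C(=O)O[C@@](CC=C(C)C)(C(=O)C1)C2=O | intermediate
30 | C2-formyl core, C2 epimers (not isolated) | CC(C)=CCC[C@]1(C)C(C=O)C[C@@]2(CC=C(C)C)C(=O)O[C@@](CC=C(C)C)(C(=O)C1)C2=O | intermediate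
31 | (2S)-C2-formyl core | CC(C)=CCC[C@]1(C)[C@@H](C=O)C[C@@]2(CC=C(C)C)C(=O)O[C@@](CC=C(C)C)(C(=O)C1)C2=O | intermediate
32 | (2S)-C2-hydroxymethyl core | CC(C)=CCC[C@]1(C)[C@@H](CO)C[C@@]2(CC=C(C)C)C(=O)O[C@@](CC=C(C)C)(C(=O)C1)C2=O | intermediate
33 | (2S)-C2-iodomethyl core | CC(C)=CCC[C@]1(C)[C@@H](CI)C[C@@]2(CC=C(C)C)C(=O)O[C@@](CC=C(C)C)(C(=O)C1)C2=O | intermediate
34 | 1-bromo-2-methylprop-1-ene | CC(C)=CBr | starting material
35 | alkylzinc iodide from 33 (not isolated) | CC(C)=CCC[C@]1(C)[C@@H](C[Zn]I)C[C@@]2(CC=C(C)C)C(=O)O[C@@](CC=C(C)C)(C(=O)C1)C2=O | intermediate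
36 | C2-prenyl core with C9 methylene (C1 S, C2 S, C4 R, C7 S) | CC(C)=CCC[C@]1(C)[C@@H](CC=C(C)C)C[C@@]2(CC=C(C)C)C(=O)O[C@@](CC=C(C)C)(C(=O)C1)C2=O | intermediate
37 | isobutyraldehyde | CC(C)C=O | starting material
38 | C8–C9 lithium enolate of 36 (not isolated) | CC(C)=CCC[C@]1(C)[C@@H](CC=C(C)C)C[C@@]2(CC=C(C)C)C(=O)O[C@@](CC=C(C)C)(C(O[Li])=C1)C2=O | intermediate
39 | C9-(1-hydroxy-2-methylpropyl) aldol adduct, C9 and carbinol centres provisional | CC(C)=CCC[C@]1(C)[C@@H](CC=C(C)C)C[C@@]2(CC=C(C)C)C(=O)O[C@@](CC=C(C)C)(C(=O)C1C(O)C(C)C)C2=O | intermediate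
40 | CNP0121153.1 (C1 R, C2 S, C4 R, C7 S, C9 R) | CC(C)=CCC[C@]1(C)[C@@H](CC=C(C)C)C[C@@]2(CC=C(C)C)C(=O)O[C@@](CC=C(C)C)(C(=O)[C@H]1C(=O)C(C)C)C2=O | target

Total step count: 21. Longest linear sequence: 17 steps (1–4, 8–10, 12–21).

Steps most likely to fail

Step 14. The ring closure may lose to intermolecular allylation and give oligomers. Alternatively, the tetronate may be allylated at oxygen and the catalyst may fail to re-ionise the hindered enol ether. The fallback separates ring closure from construction of the quaternary centre and sets out from 23. An intramolecular Mitsunobu etherification (PPh3, DIAD, toluene, high dilution) is used, a reaction in which tetronic acids are alkylated at the C10 oxygen. It gives the eight-membered cyclic allyl tetronate F1. Heating (xylene, 140 °C) then triggers a Claisen rearrangement of the allyl enol ether. Because the allyl unit is symmetric about C2, the [3,3] shift forms C3–C4 and regenerates the exocyclic methylene. The tether restricts the shift to the furanone face syn to C8. The fallback comes back to the route at 27.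

Step 15. Insertion of the hindered methylene may be too slow, because the developing CH2–B group is pushed toward the C10 carbonyl. Carbonyl reduction or catalyst decay could then take over. The fallback keeps C2 trigonal until it is protonated and sets out from 27. Rhodium-catalysed dehydrogenative borylation (B2pin2, trans-RhCl(CO)(PPh3)2, toluene/MeCN, 80 °C), known for 1,1-disubstituted alkenes, gives the exocyclic alkenyl pinacol boronate F2. Oxidation with NaBO3·4H2O (THF/H2O) delivers the enol and hence the aldehyde. The fallback comes back to the route at 30, which is equilibrated with DBU as in step 16.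

Step 12. Attack of the branched ester enolate on the neopentyl-like acylal carbonyl may be slower than self-condensation or decay of the enolate. The fallback replaces the acylation by an aldol addition to a far more reactive aldehyde-level carbon and sets out from 18. DIBAL-H (CH2Cl2, −78 °C) reduces the dioxolanone to the lactol F3. Excess enolate 21 adds to this masked α-hydroxy aldehyde with loss of pivalaldehyde and gives the dihydroxy ester F4. Parikh–Doering oxidation of the secondary carbinol gives the γ-hydroxy-β-keto ester F5. TBAF (THF, rt) then lactonises and desilylates it. The fallback comes back to the route at 23.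

Further compounds
F1 | step 14 | eight-membered cyclic allyl tetronate (C10–O–CH2–C2 enol ether) | CC(C)=CCC[C@@]1(C)CC(=O)[C@]2(CC=C(C)C)OC(=O)C(CC=C(C)C)=C2OCC1=C
F2 | step 15 | exocyclic alkenyl pinacol boronate of the bridged core | CC(C)=CCC[C@]1(C)C(=CB3OC(C)(C)C(C)(C)O3)C[C@@]2(CC=C(C)C)C(=O)O[C@@](CC=C(C)C)(C(=O)C1)C2=O
F3 | step 12 | lactol from reduction of 18 at C10 | CC(C)(C)[C@H]1OC(O)[C@](CC=C(C)C)(/C(O[Si](C)(C)C(C)(C)C)=C/[C@](C)(CCC=C(C)C)C(=C)CO[Si](C)(C)C(C)(C)C)O1
F4 | step 12 | methyl 3,4-dihydroxy-2,4-diprenyl ester (C10 carbinol, C7 tertiary alcohol) | COC(=O)C(CC=C(C)C)C(O)[C@](O)(CC=C(C)C)/C(O[Si](C)(C)C(C)(C)C)=C/[C@](C)(CCC=C(C)C)C(=C)CO[Si](C)(C)C(C)(C)C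
F5 | step 12 | γ-hydroxy-β-keto ester (C10 ketone) | COC(=O)C(CC=C(C)C)C(=O)[C@](O)(CC=C(C)C)/C(O[Si](C)(C)C(C)(C)C)=C/[C@](C)(CCC=C(C)C)C(=C)CO[Si](C)(C)C(C)(C)C
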